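**Retrosynthetic overview**
1. Target 22 ← acetylation after desilylation at C11; the 5Z olefin ← cis-semi-hydrogenation of a 13-membered cycloalkyne.
2. Key step: the 13-membered lactone ring is closed at C5≡C6 by ring-closing alkyne metathesis of an open diyne ester. The C1–O15 ester bond is made beforehand by a simple intermolecular esterification, instead of the usual Corey-lactone olefinations followed by C1–O15 macrolactonisation.
3. The cyclopentanone with its three contiguous trans centres (C8, C11, C12) ← one-pot three-component coupling of enone 11, the C13–C20 alkenyl zincate from iodide 8, and 1-iodobut-2-yne 10.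
4. Iodide 8 (15S, 13E, 17Z) ← methyl (S)-glycidate 2 + but-1-yne 1 (alkynyl epoxide opening, cis-semi-hydrogenation, Takai olefination).
5. Ring order: the cyclopentanone ring is bought in 11; the 13-membered lactone ring is the only ring built (step 10).

Assumption: the SMILES is read as natural-series PGE3 1,15-lactone 11-acetate (8R,11R,12R,15S; 5Z,13E,17Z; prostanoid numbering used for positions), and 2, 11 and hept-5-ynoic acid 17 are taken as catalogue compounds.

**Route**

Step 1
Reactants: 1 but-1-yne; 2 methyl (2S)-oxirane-2-carboxylate (methyl (S)-glycidate)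
Product: 4 methyl (2S)-2-hydroxyhept-4-ynoate, via lithium but-1-ynide 3 (not isolated)
Conditions: 1, n-BuLi, THF, −78 °C; BF3·OEt2, −78 °C; then 2, −78 °C
Reagents that add atoms: none
Why: BF3-mediated alkynylation of an epoxide (Yamaguchi–Hirao type): the alkynyl borate opens the oxirane by SN2 at its unsubstituted CH2 and is too weak a nucleophile to attack the ester at −78 °C, and since the C2–O bond is never broken the (S) centre of 2 is carried over unchanged as the future C15.

Step 2
Reactants: 4 methyl (2S)-2-hydroxyhept-4-ynoate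
Product: 5 methyl (2S,4Z)-2-hydroxyhept-4-enoate
Conditions: H2 (1 atm), Pd/CaCO3 poisoned with Pb(OAc)2, quinoline, EtOAc, rt
Reagents that add atoms: none
Why: Lindlar-type semi-hydrogenation adds H2 syn on the lead-poisoned palladium surface and stops at the cis-alkene, which fixes the 17Z geometry without touching the stereocentre.

Step 3
Reactants: 5 methyl (2S,4Z)-2-hydroxyhept-4-enoate
Product: 6 methyl (2S,4Z)-2-(triethylsilyloxy)hept-4-enoate
Conditions: Et3SiCl, imidazole, DMF, 0 °C → rt
Reagents that add atoms: triethylsilyl chloride, CC[Si](Cl)(CC)CC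
Why: Imidazole-promoted O-silylation of the secondary alcohol; the triethylsilyl ether is chosen because it survives t-BuLi and can later be cleaved in the presence of the tert-butyldimethylsilyl ether.

Step 4
Reactants: 6 methyl (2S,4Z)-2-(triethylsilyloxy)hept-4-enoate
Product: 7 (2S,4Z)-2-(triethylsilyloxy)hept-4-enal
Conditions: i-Bu2AlH (1.1 equiv), CH2Cl2, −78 °C
Reagents that add atoms: none
Why: Partial ester reduction with i-Bu2AlH stops at the aldehyde level at −78 °C for α-silyloxy esters, and the non-basic conditions leave the α-stereocentre intact (the aldehyde is used at once).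

Step 5
Reactants: 7 (2S,4Z)-2-(triethylsilyloxy)hept-4-enal
Product: 8 (1E,3S,5Z)-1-iodo-3-(triethylsilyloxy)octa-1,5-diene
Conditions: CrCl2 (6 equiv), CHI3 (2 equiv), THF/1,4-dioxane, 0 °C → rt, dark
Reagents that add atoms: iodoform, IC(I)I
Why: Takai iodo-olefination: the geminal dichromium carbenoid from CHI3 and CrCl2 adds to the aldehyde and eliminates to the (E)-alkenyl iodide (sets 13E), under non-basic conditions that do not epimerise the α-silyloxy centre.

Step 6
Reactants: 9 1-bromobut-2-yne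
Product: 10 1-iodobut-2-yne
Conditions: NaI, acetone, rt, dark
Reagents that add atoms: sodium iodide, [Na+].[I-]
Why: Finkelstein SN2 halide exchange driven by precipitation of NaBr gives the more reactive propargylic iodide needed for the enolate alkylation.

Step 7
Reactants: 8 (1E,3S,5Z)-1-iodo-3-(triethylsilyloxy)octa-1,5-diene; 11 (4R)-4-(tert-butyldimethylsilyloxy)cyclopent-2-en-1-one; 10 1-iodobut-2-yne
Product: 15 (2R,3R,4R)-2-(but-2-yn-1-yl)-4-(tert-butyldimethylsilyloxy)-3-[(1E,3S,5Z)-3-(triethylsilyloxy)octa-1,5-dien-1-yl]cyclopentan-1-one, via vinyllithium 12 (not isolated), via alkenylzincate 13 (not isolated), via zincate enolate 14 (not isolated)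
Conditions: 8, t-BuLi (2.0 equiv), Et2O, −78 °C; Me2Zn (1.0 equiv), −78 → 0 °C; 11, THF, −78 °C; HMPA, 10 (5 equiv), −78 → −40 °C
Reagents that add atoms: none
Why: Noyori-type three-component coupling (tandem conjugate addition–enolate alkylation): the alkenyl group is delivered to the enone face anti to the C11 silyloxy group (sets C12), and the regiodefined zinc enolate, which neither equilibrates nor expels the β-silyloxy group, is alkylated by the propargylic iodide anti to the new C12 side chain (sets C8), giving the all-trans 8R,11R,12R array.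

Step 8
Reactants: 15 (2R,3R,4R)-2-(but-2-yn-1-yl)-4-(tert-butyldimethylsilyloxy)-3-[(1E,3S,5Z)-3-(triethylsilyloxy)octa-1,5-dien-1-yl]cyclopentan-1-one
Product: 16 (2R,3R,4R)-2-(but-2-yn-1-yl)-4-(tert-butyldimethylsilyloxy)-3-[(1E,3S,5Z)-3-hydroxyocta-1,5-dien-1-yl]cyclopentan-1-one
Conditions: AcOH/THF/H2O (3:1:1), rt
Reagents that add atoms: none
Why: Acid-catalysed silyl ether hydrolysis removes the triethylsilyl group roughly two orders of magnitude faster than the tert-butyldimethylsilyl group, and dilute acetic acid does not eliminate the β-silyloxy ketone or break the C15–O bond.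

Step 9
Reactants: 16 (2R,3R,4R)-2-(but-2-yn-1-yl)-4-(tert-butyldimethylsilyloxy)-3-[(1E,3S,5Z)-3-hydroxyocta-1,5-dien-1-yl]cyclopentan-1-one; 17 hept-5-ynoic acid
Product: 18 (1E,3S,5Z)-1-[(1R,2R,5R)-2-(but-2-yn-1-yl)-5-(tert-butyldimethylsilyloxy)-3-oxocyclopentyl]octa-1,5-dien-3-yl hept-5-ynoate
Conditions: N,N'-dicyclohexylcarbodiimide, 4-(dimethylamino)pyridine (cat.), CH2Cl2, 0 °C → rt
Reagents that add atoms: none
Why: Steglich esterification acylates the C15 oxygen, so the carbinol C–O bond is untouched and 15S is retained, and catalytic 4-(dimethylamino)pyridine at 0 °C is too mild to eliminate the β-silyloxy ketone.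

Step 10
Reactants: 18 (1E,3S,5Z)-1-[(1R,2R,5R)-2-(but-2-yn-1-yl)-5-(tert-butyldimethylsilyloxy)-3-oxocyclopentyl]octa-1,5-dien-3-yl hept-5-ynoate
Product: 19 (8R,11R,12R,13E,15S,17Z)-11-(tert-butyldimethylsilyloxy)-9-oxoprosta-13,17-dien-5-yn-1,15-olide (13-membered cycloalkyne lactone)
Conditions: Mo(≡CC6H4-4-OMe)(OSiPh3)3 (5–10 mol%), 5 Å molecular sieves, toluene (0.002 M), rt → 60 °C
Reagents that add atoms: none
Why: Ring-closing alkyne metathesis joins the two methyl-capped alkynes at C5≡C6 with loss of but-2-yne, which the sieves absorb to drive the equilibrium, and the molybdenum alkylidyne leaves the two olefins, the ketone, the ester and the silyl ether untouched so no stereocentre or olefin geometry is affected.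

Step 11
Reactants: 19 (8R,11R,12R,13E,15S,17Z)-11-(tert-butyldimethylsilyloxy)-9-oxoprosta-13,17-dien-5-yn-1,15-olide
Product: 20 (5Z,8R,11R,12R,13E,15S,17Z)-11-(tert-butyldimethylsilyloxy)-9-oxoprosta-5,13,17-trien-1,15-olide
Conditions: H2 (1 atm), Pd/CaCO3 poisoned with Pb(OAc)2, quinoline, hexane/EtOAc, rt
Reagents that add atoms: none
Why: Lindlar-type syn semi-hydrogenation of the ring alkyne gives only the 5Z olefin, and the poisoned catalyst does not reduce or isomerise the 13E and 17Z disubstituted olefins.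

Step 12
Reactants: 20 (5Z,8R,11R,12R,13E,15S,17Z)-11-(tert-butyldimethylsilyloxy)-9-oxoprosta-5,13,17-trien-1,15-olide
Product: 21 (5Z,8R,11R,12R,13E,15S,17Z)-11-hydroxy-9-oxoprosta-5,13,17-trien-1,15-olide (PGE3 1,15-lactone)
Conditions: aq. HF (48%), MeCN, 0 °C → rt
Reagents that add atoms: none
Why: Fluoride-driven acidic desilylation cleaves the Si–O bond without the basic conditions that would dehydrate the β-hydroxy ketone or epimerise C8.

Step 13
Reactants: 21 (5Z,8R,11R,12R,13E,15S,17Z)-11-hydroxy-9-oxoprosta-5,13,17-trien-1,15-olide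
Product: 22 (5Z,8R,11R,12R,13E,15S,17Z)-11-acetoxy-9-oxoprosta-5,13,17-trien-1,15-olide (target)
Conditions: Ac2O, pyridine, CH2Cl2, 0 °C, short reaction time
Reagents that add atoms: acetic anhydride, CC(=O)OC(C)=O
Why: Pyridine-mediated O-acetylation occurs at oxygen with retention at C11, and keeping it cold and brief avoids E1cB loss of acetic acid to the cross-conjugated enone.

**Compound list**
1 | but-1-yne | CCC#C | starting material
2 | methyl (2S)-oxirane-2-carboxylate (methyl (S)-glycidate) | COC(=O)[C@@H]1CO1 | starting material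
3 | lithium but-1-ynide (formed in the flask) | [Li]C#CCC | intermediate
4 | methyl (2S)-2-hydroxyhept-4-ynoate | CCC#CC[C@H](O)C(=O)OC | intermediate
5 | methyl (2S,4Z)-2-hydroxyhept-4-enoate | CC/C=C\C[C@H](O)C(=O)OC | intermediate
6 | methyl (2S,4Z)-2-(triethylsilyloxy)hept-4-enoate | CC/C=C\C[C@H](O[Si](CC)(CC)CC)C(=O)OC | intermediate
7 | (2S,4Z)-2-(triethylsilyloxy)hept-4-enal | CC/C=C\C[C@H](O[Si](CC)(CC)CC)C=O | intermediate
8 | (1E,3S,5Z)-1-iodo-3-(triethylsilyloxy)octa-1,5-diene | CC/C=C\C[C@H](O[Si](CC)(CC)CC)/C=C/I | intermediate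
9 | 1-bromobut-2-yne | CC#CCBr | starting material
10 | 1-iodobut-2-yne | CC#CCI | intermediate
11 | (4R)-4-(tert-butyldimethylsilyloxy)cyclopent-2-en-1-one | O=C1C=C[C@H](O[Si](C)(C)C(C)(C)C)C1 | starting material
12 | [(1E,3S,5Z)-3-(triethylsilyloxy)octa-1,5-dien-1-yl]lithium (formed in the flask) | CC/C=C\C[C@H](O[Si](CC)(CC)CC)/C=C/[Li] | intermediate
13 | lithium dimethyl[(1E,3S,5Z)-3-(triethylsilyloxy)octa-1,5-dien-1-yl]zincate (formed in the flask) | CC/C=C\C[C@H](O[Si](CC)(CC)CC)/C=C/[Zn-](C)C.[Li+] | intermediate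
14 | lithium dimethylzincate C1=C2 enolate of (3R,4R)-4-(tert-butyldimethylsilyloxy)-3-[(1E,3S,5Z)-3-(triethylsilyloxy)octa-1,5-dien-1-yl]cyclopentan-1-one (formed in the flask) | CC/C=C\C[C@H](O[Si](CC)(CC)CC)/C=C/[C@H]1[C@H](O[Si](C)(C)C(C)(C)C)CC(O[Zn-](C)C)=C1.[Li+] | intermediate
15 | (2R,3R,4R)-2-(but-2-yn-1-yl)-4-(tert-butyldimethylsilyloxy)-3-[(1E,3S,5Z)-3-(triethylsilyloxy)octa-1,5-dien-1-yl]cyclopentan-1-one | CC/C=C\C[C@H](O[Si](CC)(CC)CC)/C=C/[C@H]1[C@H](O[Si](C)(C)C(C)(C)C)CC(=O)[C@@H]1CC#CC | intermediate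
16 | (2R,3R,4R)-2-(but-2-yn-1-yl)-4-(tert-butyldimethylsilyloxy)-3-[(1E,3S,5Z)-3-hydroxyocta-1,5-dien-1-yl]cyclopentan-1-one | CC/C=C\C[C@H](O)/C=C/[C@H]1[C@H](O[Si](C)(C)C(C)(C)C)CC(=O)[C@@H]1CC#CC | intermediate
17 | hept-5-ynoic acid | CC#CCCCC(=O)O | starting material
18 | (1E,3S,5Z)-1-[(1R,2R,5R)-2-(but-2-yn-1-yl)-5-(tert-butyldimethylsilyloxy)-3-oxocyclopentyl]octa-1,5-dien-3-yl hept-5-ynoate | CC/C=C\C[C@H](OC(=O)CCCC#CC)/C=C/[C@H]1[C@H](O[Si](C)(C)C(C)(C)C)CC(=O)[C@@H]1CC#CC | intermediate
19 | (8R,11R,12R,13E,15S,17Z)-11-(tert-butyldimethylsilyloxy)-9-oxoprosta-13,17-dien-5-yn-1,15-olide | CC/C=C\C[C@H]1/C=C/[C@H]2[C@H](O[Si](C)(C)C(C)(C)C)CC(=O)[C@@H]2CC#CCCCC(=O)O1 | intermediate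
20 | (5Z,8R,11R,12R,13E,15S,17Z)-11-(tert-butyldimethylsilyloxy)-9-oxoprosta-5,13,17-trien-1,15-olide | CC/C=C\C[C@H]1/C=C/[C@H]2[C@H](O[Si](C)(C)C(C)(C)C)CC(=O)[C@@H]2C/C=C\CCCC(=O)O1 | intermediate
21 | (5Z,8R,11R,12R,13E,15S,17Z)-11-hydroxy-9-oxoprosta-5,13,17-trien-1,15-olide (PGE3 1,15-lactone) | CC/C=C\C[C@H]1/C=C/[C@H]2[C@H](O)CC(=O)[C@@H]2C/C=C\CCCC(=O)O1 | intermediate
22 | (5Z,8R,11R,12R,13E,15S,17Z)-11-acetoxy-9-oxoprosta-5,13,17-trien-1,15-olide (PGE3 1,15-lactone 11-acetate) | CC/C=C\C[C@H]1/C=C/[C@H]2[C@H](OC(C)=O)CC(=O)[C@@H]2C/C=C\CCCC(=O)O1 | target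

**Step count and risk**

Total step count: 13. Longest linear sequence: 12 steps (steps 1–5, then 7–13; step 6 is a one-step side branch).

Most likely to fail, first: step 7. The propargylic alkylation of the enolate must outrun proton exchange and loss of the C11 silyloxy group. The fallback sets out from the zincate enolate 14, made from 8 and 11 exactly as in step 7, and replaces the alkylation by aldol capture and radical deoxygenation. Enolate 14 is quenched at −78 °C with but-2-ynal (CC#CC=O) to give (2S,3R,4R)-4-(tert-butyldimethylsilyloxy)-2-(1-hydroxybut-2-yn-1-yl)-3-[(1E,3S,5Z)-3-(triethylsilyloxy)octa-1,5-dien-1-yl]cyclopentan-1-one F1 as a mixture of carbinol epimers. Phenyl chlorothionoformate with pyridine and catalytic 4-(dimethylamino)pyridine converts it into the corresponding O-phenyl thionocarbonate F2. Bu3SnH with azobisisobutyronitrile in toluene at 80 °C (Barton–McCombie deoxygenation) then removes the C7 oxygen, and the route is rejoined at 15.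

Second: step 10. The ring-closing alkyne metathesis has to form a strained 13-membered enyne lactone in the presence of a free ketone. The fallback gives up the metathesis closure and returns to ester-bond ring closure. It again sets out from enolate 14, which is alkylated under the step 7 conditions with methyl (5Z)-7-iodohept-5-enoate (COC(=O)CCC/C=C\CI) to give methyl (5Z)-7-[(1R,2R,3R)-3-(tert-butyldimethylsilyloxy)-5-oxo-2-[(1E,3S,5Z)-3-(triethylsilyloxy)octa-1,5-dien-1-yl]cyclopentyl]hept-5-enoate F3. AcOH/THF/H2O removes the triethylsilyl group to give the 15-hydroxy methyl ester F4. Porcine liver esterase in pH 7 phosphate buffer/acetone hydrolyses the methyl ester without harming the β-silyloxy ketone and gives the seco acid F5. Corey–Nicolaou macrolactonisation (2,2'-dipyridyl disulfide and PPh3, then slow addition to refluxing xylene) closes the lactone, and the route is rejoined at 20, so steps 10 and 11 are bypassed.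

Third: step 5. The Takai olefination can give an unsatisfactory E/Z ratio or a low yield on the sensitive α-silyloxy aldehyde. The fallback sets out from aldehyde 7 and installs the iodoalkene through an alkyne. Ohira–Bestmann homologation (dimethyl (1-diazo-2-oxopropyl)phosphonate, K2CO3, MeOH, 0 °C) gives triethyl{[(3S,5Z)-oct-5-en-1-yn-3-yl]oxy}silane F6. Hydrozirconation with Cp2Zr(H)Cl in THF, where the terminal alkyne reacts far faster than the internal cis-alkene and adds syn with zirconium at the terminus, followed by I2, gives only the (E)-alkenyl iodide, and the route is rejoined at 8.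

**Further compounds**
F1 | step 7 | (2S,3R,4R)-4-(tert-butyldimethylsilyloxy)-2-(1-hydroxybut-2-yn-1-yl)-3-[(1E,3S,5Z)-3-(triethylsilyloxy)octa-1,5-dien-1-yl]cyclopentan-1-one (carbinol epimers) | CC/C=C\C[C@H](O[Si](CC)(CC)CC)/C=C/[C@H]1[C@H](O[Si](C)(C)C(C)(C)C)CC(=O)[C@@H]1C(O)C#CC
F2 | step 7 | O-phenyl thionocarbonate of F1 | CC/C=C\C[C@H](O[Si](CC)(CC)CC)/C=C/[C@H]1[C@H](O[Si](C)(C)C(C)(C)C)CC(=O)[C@@H]1C(OC(=S)Oc2ccccc2)C#CC
F3 | step 10 | methyl (5Z)-7-[(1R,2R,3R)-3-(tert-butyldimethylsilyloxy)-5-oxo-2-[(1E,3S,5Z)-3-(triethylsilyloxy)octa-1,5-dien-1-yl]cyclopentyl]hept-5-enoate | CC/C=C\C[C@H](O[Si](CC)(CC)CC)/C=C/[C@H]1[C@H](O[Si](C)(C)C(C)(C)C)CC(=O)[C@@H]1C/C=C\CCCC(=O)OC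
F4 | step 10 | methyl (5Z)-7-[(1R,2R,3R)-3-(tert-butyldimethylsilyloxy)-2-[(1E,3S,5Z)-3-hydroxyocta-1,5-dien-1-yl]-5-oxocyclopentyl]hept-5-enoate | CC/C=C\C[C@H](O)/C=C/[C@H]1[C@H](O[Si](C)(C)C(C)(C)C)CC(=O)[C@@H]1C/C=C\CCCC(=O)OC
F5 | step 10 | (5Z)-7-[(1R,2R,3R)-3-(tert-butyldimethylsilyloxy)-2-[(1E,3S,5Z)-3-hydroxyocta-1,5-dien-1-yl]-5-oxocyclopentyl]hept-5-enoic acid | CC/C=C\C[C@H](O)/C=C/[C@H]1[C@H](O[Si](C)(C)C(C)(C)C)CC(=O)[C@@H]1C/C=C\CCCC(=O)O
F6 | step 5 | triethyl{[(3S,5Z)-oct-5-en-1-yn-3-yl]oxy}silane | CC/C=C\C[C@H](O[Si](CC)(CC)CC)C#C
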